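## Retrosynthetic overview

1. Locants: C1 = ester carbon, C2 = its α-carbon, O1–O2–C3–C4–C5–C6 = the 1,2-dioxane (O2 on C3, O1 on C6), C7–C12 = side chain up to the cyclohexene. Target ⇒ diimide saturation of C7=C8 ⇒ Wittig union of a C1–C7 dioxane aldehyde with a C8–C12 allylic ylide that brings the trimethylcyclohexene ring ready-made from dihydro-β-ionone.
2. Dioxane core ⇒ key step: H2O2 as a two-oxygen linchpin between two strained C–O electrophiles of one acyclic chain. It first opens a 2,2-disubstituted oxirane at its tertiary carbon (O1–C6, inversion), then C4 of a cis-β-lactone (O2–C3, inversion, 6-exo-tet). This frees CO2H (C1) and CH2OH (C7, the later Wittig handle).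
3. Epoxy-β-lactone ⇒ catalytic asymmetric acyl halide–aldehyde cyclocondensation of propionyl chloride with 4-[(2S)-2-methyloxiran-2-yl]butanal ⇒ ozonolysis of an allyl-extended (S)-2-methylglycidyl tosylate ⇒ Sharpless epoxidation of methallyl alcohol.
4. Enabling feature: in the ring O1–O2–C3–C4–C5–C6 the secondary C3 lies β to the C1 carbonyl, and the quaternary C6 carries a methyl group and an exocyclic CH2 (C7), 1,4 to C3. Each ring C–O bond can therefore come from stereospecific opening of a strained ring (β-lactone at C3, oxirane at C6), so no ring conformation has to tell CH3 from CH2R at C6.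
5. Ring order: the cyclohexene is never formed in the route (bought in); oxirane and oxetanone are temporary rings consumed in step 5; the 1,2-dioxane is the only skeletal ring the route closes, and the last ring closure of all.

Key step: step 5

Assumption: O-trimethylsilylquinidine is taken to deliver the (3S,4R)-cis-β-lactone in step 4; should the sense of induction be the reverse, its pseudoenantiomer O-trimethylsilylquinine is used with no other change.

## Route

Step 1
Reactants: 1 2-methylprop-2-en-1-ol (methallyl alcohol)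
Product: 3 [(2S)-2-methyloxiran-2-yl]methyl 4-methylbenzenesulfonate, via epoxy alcohol 2 (not isolated)
Conditions: Ti(OiPr)4 (cat.), D-(−)-diisopropyl tartrate (cat.), cumene hydroperoxide, 4 Å MS, CH2Cl2, −20 °C; then TsCl, Et3N, DMAP (cat.), −10 °C
Reagents that add atoms: cumene hydroperoxide, CC(C)(OO)c1ccccc1; p-toluenesulfonyl chloride, Cc1ccc(cc1)S(=O)(=O)Cl
Why: Sharpless asymmetric epoxidation with in situ tosylation of the water-soluble epoxy alcohol: the titanium catalyst made from the unnatural D-(−)-tartrate should deliver oxygen to the alkene face that gives (R)-2, which becomes (S)-3 on sulfonylation only through the change of CIP priorities, and recrystallisation of 3 should upgrade its ee.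

Step 2
Reactants: 3 [(2S)-2-methyloxiran-2-yl]methyl 4-methylbenzenesulfonate
Product: 5 (2S)-2-(but-3-en-1-yl)-2-methyloxirane, via hydroxy tosylate 4 (not isolated)
Conditions: CH2=CHCH2MgCl, CuI (cat.), THF, −40 to 0 °C; aqueous work-up; then K2CO3, MeOH, rt
Reagents that add atoms: allylmagnesium chloride, C=CC[Mg]Cl
Why: Copper-catalysed Grignard opening of the glycidyl sulfonate at the unhindered oxirane CH2 followed by base-induced re-closure (3-exo-tet) of the tertiary alkoxide onto CH2OTs, a net epoxide migration in which no bond to the quaternary carbon is broken, so that its configuration is retained while the former CH2OTs carbon becomes the oxirane CH2 (later C7) and the former oxirane CH2 becomes C5.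

Step 3
Reactants: 5 (2S)-2-(but-3-en-1-yl)-2-methyloxirane
Product: 7 4-[(2S)-2-methyloxiran-2-yl]butanal, via ozonide 6 (not isolated)
Conditions: O3, CH2Cl2, −78 °C; then Me2S, −78 °C to rt
Reagents that add atoms: ozone, [O-][O+]=O
Why: Ozonolysis with reductive work-up should cleave the only C=C bond to the aldehyde (C3) and leave the oxirane, which is inert to ozone, untouched, with no stereocentre involved.

Step 4
Reactants: 7 4-[(2S)-2-methyloxiran-2-yl]butanal
Product: 8 (3S,4R)-3-methyl-4-{2-[(2S)-2-methyloxiran-2-yl]ethyl}oxetan-2-one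
Conditions: EtCOCl, iPr2NEt, O-trimethylsilylquinidine (10 mol %), LiClO4, CH2Cl2/Et2O, −78 °C
Reagents that add atoms: propionyl chloride, CCC(=O)Cl
Why: Catalytic asymmetric acyl halide–aldehyde cyclocondensation (formal ketene–aldehyde [2+2] cycloaddition through an alkaloid-bound methylketene enolate, LiClO4-assisted aldol addition and lactonisation) should give the cis-3,4-disubstituted β-lactone, both new stereocentres (target C2 and the still uninverted C3) being set by the cinchona catalyst and not by the remote oxirane.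

Step 5
Reactants: 8 (3S,4R)-3-methyl-4-{2-[(2S)-2-methyloxiran-2-yl]ethyl}oxetan-2-one
Product: 10 (2S)-2-[(3S,6R)-6-(hydroxymethyl)-6-methyl-1,2-dioxan-3-yl]propanoic acid, via hydroperoxide 9 (not isolated)
Conditions: (a) H2O2 (anhydrous, in Et2O), H3PMo12O40 (cat.), 0 °C to rt, then aqueous wash; (b) Cs2CO3, DMF, 0 °C, then 1 M HCl
Reagents that add atoms: hydrogen peroxide, OO
Why: Proposed new method: stage (a) is the known H3PMo12O40-catalysed perhydrolysis of an epoxide, in which H2O2 attacks the acid-activated 2,2-disubstituted oxirane at its tertiary carbon in a borderline SN2 event with inversion and so fixes C6; stage (b), the new part, lets the peroxy anion of 9 displace the lactone oxygen at C4 of the oxetanone (target C3) from the back side, with the carboxylate as leaving group. The closest known reaction types are the alkyl–oxygen (SN2) opening of β-lactones at the β-carbon by soft nucleophiles such as thiolates, azide and carboxylates, and the base-mediated intramolecular alkylation of hydroperoxides by secondary sulfonates, halides and epoxides that is a standard entry to 1,2-dioxanes. The 1,2-dioxane is closed through its O2–C3 bond in a 6-exo-tet mode. C3 arises by inversion of the (4R)-lactone carbon and C6 by inversion of the (2S)-oxirane carbon, while C2 is carried unchanged from the cis-lactone, so all three stereocentres rest on stereospecific displacements and not on a ring conformation, which could not distinguish CH3 from CH2OH at C6. The step needs the peroxy anion to win over the primary alkoxide (the hydroperoxide is the stronger acid by several pKa units and an alpha-effect nucleophile), alkyl–oxygen over acyl–oxygen cleavage (acyl attack would need an eight-membered perester) and no E1cB opening of the lactone (carbonate cannot enolise it); excess H2O2 is washed out before the base is added so that HOO– cannot attack the lactone.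

Step 6
Reactants: 10 (2S)-2-[(3S,6R)-6-(hydroxymethyl)-6-methyl-1,2-dioxan-3-yl]propanoic acid
Product: 11 methyl (2S)-2-[(3S,6R)-6-(hydroxymethyl)-6-methyl-1,2-dioxan-3-yl]propanoate
Conditions: Me3SiCHN2, MeOH/toluene, 0 °C
Reagents that add atoms: (trimethylsilyl)diazomethane, C[Si](C)(C)C=[N+]=[N-]
Why: Methyl esterification of the carboxylic acid with (trimethylsilyl)diazomethane in methanol, a neutral O-methylation that should spare the peroxide, the primary alcohol and all three stereocentres.

Step 7
Reactants: 11 methyl (2S)-2-[(3S,6R)-6-(hydroxymethyl)-6-methyl-1,2-dioxan-3-yl]propanoate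
Product: 12 methyl (2S)-2-[(3S,6R)-6-formyl-6-methyl-1,2-dioxan-3-yl]propanoate
Conditions: Dess–Martin periodinane, CH2Cl2, 0 °C to rt
Reagents that add atoms: none
Why: Dess–Martin oxidation of the neopentyl-type primary alcohol to the aldehyde under mild conditions that dialkyl peroxides tolerate, the product having a quaternary α-carbon and therefore no way to enolise or epimerise.

Step 8
Reactants: 13 4-(2,6,6-trimethylcyclohex-1-en-1-yl)butan-2-one (dihydro-β-ionone)
Product: 14 ethyl (2E)-3-methyl-5-(2,6,6-trimethylcyclohex-1-en-1-yl)pent-2-enoate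
Conditions: (EtO)2P(O)CH2CO2Et, NaH, THF, 0 °C to reflux
Reagents that add atoms: triethyl phosphonoacetate, CCOC(=O)CP(=O)(OCC)OCC
Why: Horner–Wadsworth–Emmons olefination of the methyl ketone should give mainly the (E)-enoate (ester trans to the larger CH2CH2R group), the minor (Z)-isomer being removed by chromatography so that the C9=C10 geometry of the target is fixed here.

Step 9
Reactants: 14 ethyl (2E)-3-methyl-5-(2,6,6-trimethylcyclohex-1-en-1-yl)pent-2-enoate
Product: 15 (2E)-3-methyl-5-(2,6,6-trimethylcyclohex-1-en-1-yl)pent-2-en-1-ol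
Conditions: iBu2AlH, CH2Cl2, −78 °C
Reagents that add atoms: none
Why: 1,2-Reduction of the α,β-unsaturated ester to the allylic alcohol with iBu2AlH, which leaves the alkene geometry untouched.

Step 10
Reactants: 15 (2E)-3-methyl-5-(2,6,6-trimethylcyclohex-1-en-1-yl)pent-2-en-1-ol
Product: 16 2-[(3E)-5-bromo-3-methylpent-3-en-1-yl]-1,3,3-trimethylcyclohex-1-ene
Conditions: PBr3, Et2O, −10 °C
Reagents that add atoms: phosphorus tribromide, BrP(Br)Br
Why: Bromination of the primary allylic alcohol with PBr3 (SN2 at the primary carbon at low temperature) should give the primary (E)-bromide without allylic transposition.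

Step 11
Reactants: 16 2-[(3E)-5-bromo-3-methylpent-3-en-1-yl]-1,3,3-trimethylcyclohex-1-ene
Product: 17 [(2E)-3-methyl-5-(2,6,6-trimethylcyclohex-1-en-1-yl)pent-2-en-1-yl]triphenylphosphonium bromide
Conditions: PPh3, toluene, rt
Reagents that add atoms: triphenylphosphine, c1ccc(cc1)P(c1ccccc1)c1ccccc1
Why: Quaternisation of triphenylphosphine by the primary allylic bromide (SN2) to the Wittig salt.

Step 12
Reactants: 12 methyl (2S)-2-[(3S,6R)-6-formyl-6-methyl-1,2-dioxan-3-yl]propanoate; 17 [(2E)-3-methyl-5-(2,6,6-trimethylcyclohex-1-en-1-yl)pent-2-en-1-yl]triphenylphosphonium bromide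
Product: 19 methyl (2S)-2-[(3S,6R)-6-methyl-6-[(3E)-4-methyl-6-(2,6,6-trimethylcyclohex-1-en-1-yl)hexa-1,3-dien-1-yl]-1,2-dioxan-3-yl]propanoate (new C1'=C2' bond as an E/Z mixture), via ylide 18 (not isolated)
Conditions: NaN(SiMe3)2, THF, −78 °C; then 12, −78 to 0 °C
Reagents that add atoms: none
Why: Wittig olefination under lithium-free conditions, in which the semi-stabilised allylic ylide should add through its α-carbon to the non-enolisable aldehyde at low temperature and collapse via the oxaphosphetane without a free β-peroxy alkoxide, the geometry of the new C7=C8 bond being irrelevant because it is saturated in step 13 while the (E)-C9=C10 bond is carried over from 17.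

Step 13
Reactants: 19 methyl (2S)-2-[(3S,6R)-6-methyl-6-[(3E)-4-methyl-6-(2,6,6-trimethylcyclohex-1-en-1-yl)hexa-1,3-dien-1-yl]-1,2-dioxan-3-yl]propanoate
Product: 20 methyl (2S)-2-[(3S,6S)-6-methyl-6-[(3E)-4-methyl-6-(2,6,6-trimethylcyclohex-1-en-1-yl)hex-3-en-1-yl]-1,2-dioxan-3-yl]propanoate
Conditions: KO2CN=NCO2K, AcOH, MeOH/CH2Cl2, 0 °C to rt
Reagents that add atoms: none
Why: Diimide reduction (concerted syn transfer of H2 from HN=NH) should saturate the 1,2-disubstituted terminus of the diene much faster than the trisubstituted and tetrasubstituted alkenes and leave the O–O bond and the ester untouched, as is usual for unsaturated cyclic peroxides, with no stereocentre affected.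

## Compound list

1 | 2-methylprop-2-en-1-ol | C=C(C)CO | starting material
2 | [(2R)-2-methyloxiran-2-yl]methanol | OC[C@]1(C)CO1 | intermediate (not isolated)
3 | [(2S)-2-methyloxiran-2-yl]methyl 4-methylbenzenesulfonate | Cc1ccc(cc1)S(=O)(=O)OC[C@]1(C)CO1 | intermediate
4 | (2S)-2-hydroxy-2-methylhex-5-en-1-yl 4-methylbenzenesulfonate | Cc1ccc(cc1)S(=O)(=O)OC[C@](O)(C)CCC=C | intermediate (not isolated)
5 | (2S)-2-(but-3-en-1-yl)-2-methyloxirane | C=CCC[C@@]1(C)CO1 | intermediate
6 | 3-{2-[(2S)-2-methyloxiran-2-yl]ethyl}-1,2,4-trioxolane (both epimers at the trioxolane carbon) | C1OC(CC[C@@]2(C)CO2)OO1 | intermediate (not isolated)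
7 | 4-[(2S)-2-methyloxiran-2-yl]butanal | O=CCC[C@@]1(C)CO1 | intermediate
8 | (3S,4R)-3-methyl-4-{2-[(2S)-2-methyloxiran-2-yl]ethyl}oxetan-2-one | C[C@@H]1C(=O)O[C@@H]1CC[C@@]2(C)CO2 | intermediate
9 | (3S,4R)-4-[(3R)-3-hydroperoxy-4-hydroxy-3-methylbutyl]-3-methyloxetan-2-one | C[C@@H]1C(=O)O[C@@H]1CC[C@](C)(CO)OO | intermediate (not isolated)
10 | (2S)-2-[(3S,6R)-6-(hydroxymethyl)-6-methyl-1,2-dioxan-3-yl]propanoic acid | OC(=O)[C@@H](C)[C@@H]1CC[C@](C)(CO)OO1 | intermediate
11 | methyl (2S)-2-[(3S,6R)-6-(hydroxymethyl)-6-methyl-1,2-dioxan-3-yl]propanoate | COC(=O)[C@@H](C)[C@@H]1CC[C@](C)(CO)OO1 | intermediate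
12 | methyl (2S)-2-[(3S,6R)-6-formyl-6-methyl-1,2-dioxan-3-yl]propanoate | COC(=O)[C@@H](C)[C@@H]1CC[C@](C)(C=O)OO1 | intermediate
13 | 4-(2,6,6-trimethylcyclohex-1-en-1-yl)butan-2-one (dihydro-β-ionone) | CC(=O)CCC1=C(C)CCCC1(C)C | starting material
14 | ethyl (2E)-3-methyl-5-(2,6,6-trimethylcyclohex-1-en-1-yl)pent-2-enoate | CCOC(=O)/C=C(\C)CCC1=C(C)CCCC1(C)C | intermediate
15 | (2E)-3-methyl-5-(2,6,6-trimethylcyclohex-1-en-1-yl)pent-2-en-1-ol | OC/C=C(\C)CCC1=C(C)CCCC1(C)C | intermediate
16 | 2-[(3E)-5-bromo-3-methylpent-3-en-1-yl]-1,3,3-trimethylcyclohex-1-ene | BrC/C=C(\C)CCC1=C(C)CCCC1(C)C | intermediate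
17 | [(2E)-3-methyl-5-(2,6,6-trimethylcyclohex-1-en-1-yl)pent-2-en-1-yl]triphenylphosphonium bromide | [Br-].C(/C=C(\C)CCC1=C(C)CCCC1(C)C)[P+](c2ccccc2)(c3ccccc3)c4ccccc4 | intermediate
18 | [(2E)-3-methyl-5-(2,6,6-trimethylcyclohex-1-en-1-yl)pent-2-en-1-ylidene]triphenylphosphorane | C(/C=C(\C)CCC1=C(C)CCCC1(C)C)=P(c2ccccc2)(c3ccccc3)c4ccccc4 | intermediate (not isolated)
19 | methyl (2S)-2-[(3S,6R)-6-methyl-6-[(3E)-4-methyl-6-(2,6,6-trimethylcyclohex-1-en-1-yl)hexa-1,3-dien-1-yl]-1,2-dioxan-3-yl]propanoate (1E/1Z mixture; SMILES drawn without a descriptor at that bond) | COC(=O)[C@@H](C)[C@@H]1CC[C@](C)(C=C/C=C(\C)CCC2=C(C)CCCC2(C)C)OO1 | intermediate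
20 | methyl (2S)-2-[(3S,6S)-6-methyl-6-[(3E)-4-methyl-6-(2,6,6-trimethylcyclohex-1-en-1-yl)hex-3-en-1-yl]-1,2-dioxan-3-yl]propanoate | COC(=O)[C@@H](C)[C@@H]1CC[C@](C)(CC/C=C(\C)CCC2=C(C)CCCC2(C)C)OO1 | target

## Step count and risks

Total step count: 13. Longest linear sequence: 9 steps (steps 1–7, 12, 13); the side-chain fragment takes 4 steps (8–11).

Steps most likely to fail:

Step 5 (carries the label). What may go wrong: partial ionisation at the tertiary oxirane carbon during perhydrolysis would erode the configuration at C6. After deprotonation, acyl attack or oligomerisation could compete with the 6-exo-tet alkyl–oxygen cleavage, or the β-hydroxy hydroperoxide could fragment under base. Fallback (known chemistry, the classical conjugate-addition closure): it sets out from aldehyde 7. Wittig reaction with methyl 2-(triphenylphosphoranylidene)propanoate (CH2Cl2, rt) should give methyl (2E)-2-methyl-5-[(2S)-2-methyloxiran-2-yl]pent-2-enoate F1. The same H3PMo12O40-catalysed perhydrolysis should give methyl (2E,6R)-6-hydroperoxy-7-hydroxy-2,6-dimethylhept-2-enoate F2. Et2NH in CF3CH2OH should then close the dioxane by intramolecular oxa-Michael addition of the hydroperoxide (6-exo-trig), and the route is rejoined at 11. C6 stays fixed by the epoxide opening, but C3 and C2 would then be set under weak substrate control, so 11 would have to be separated from its C2/C3 diastereomers by chromatography.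

Step 12. What may go wrong: the basic ylide may deprotonate the peroxide (Kornblum–DeLaMare cleavage at C3–H, or E1cB ring opening after enolisation at C2). The delocalised allylic ylide may also scramble the C9=C10 geometry before it adds. Fallback (no allylic carbanion, geometry fixed by carbometalation): it sets out from 12 and 13 and returns at 20.
- Ohira–Bestmann homologation of 12 (dimethyl (1-diazo-2-oxopropyl)phosphonate, K2CO3, MeOH, 0 °C) should give methyl (2S)-2-[(3S,6R)-6-ethynyl-6-methyl-1,2-dioxan-3-yl]propanoate F3.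
- Ketone 13 is converted with LiN(iPr)2 and ClP(O)(OEt)2 into diethyl 4-(2,6,6-trimethylcyclohex-1-en-1-yl)but-1-en-2-yl phosphate F4, and with more LiN(iPr)2 into 2-(but-3-yn-1-yl)-1,3,3-trimethylcyclohex-1-ene F5.
- Zirconium-catalysed carboalumination (Me3Al, Cp2ZrCl2 cat.) gives dimethyl[(1E)-2-methyl-4-(2,6,6-trimethylcyclohex-1-en-1-yl)but-1-en-1-yl]alumane F6, and iodinolysis gives 2-[(3E)-4-iodo-3-methylbut-3-en-1-yl]-1,3,3-trimethylcyclohex-1-ene F7.
- Sonogashira coupling of F3 with F7 (Pd(PPh3)4, CuI, iPr2NH, THF, rt) should give methyl (2S)-2-[(3S,6R)-6-methyl-6-[(3E)-4-methyl-6-(2,6,6-trimethylcyclohex-1-en-1-yl)hex-3-en-1-yn-1-yl]-1,2-dioxan-3-yl]propanoate F8.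
- Excess diimide under the conditions of step 13 should saturate the triple bond by way of the (1Z)-isomer of 19 and deliver 20.

Step 13. What may go wrong: the conjugated diene may be reduced with too little discrimination between its di- and trisubstituted ends (over-reduction), or the reduction next to the quaternary centre may stall. Fallback (no diene is ever formed): it sets out from 12 and returns at 20. Methylenation (Ph3PCH3Br, KN(SiMe3)2, THF, −78 °C) should give methyl (2S)-2-[(3S,6R)-6-ethenyl-6-methyl-1,2-dioxan-3-yl]propanoate F9. Hydroboration with 9-borabicyclo[3.3.1]nonane (THF, 0 °C to rt) should give methyl (2S)-2-[(3S,6S)-6-[2-(9-borabicyclo[3.3.1]nonan-9-yl)ethyl]-6-methyl-1,2-dioxan-3-yl]propanoate F10. B-alkyl Suzuki–Miyaura coupling with the vinyl iodide F7, made as in the fallback to step 12 (Pd(dppf)Cl2, AsPh3, Cs2CO3, DMF/THF/H2O, rt), should give 20 directly with the C7–C8 bond already saturated.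

Further compounds
F1 | step 5 | methyl (2E)-2-methyl-5-[(2S)-2-methyloxiran-2-yl]pent-2-enoate | COC(=O)/C(C)=C/CC[C@@]1(C)CO1
F2 | step 5 | methyl (2E,6R)-6-hydroperoxy-7-hydroxy-2,6-dimethylhept-2-enoate | COC(=O)/C(C)=C/CC[C@](C)(CO)OO
F3 | step 12 | methyl (2S)-2-[(3S,6R)-6-ethynyl-6-methyl-1,2-dioxan-3-yl]propanoate | COC(=O)[C@@H](C)[C@@H]1CC[C@](C)(C#C)OO1
F4 | step 12 | diethyl 4-(2,6,6-trimethylcyclohex-1-en-1-yl)but-1-en-2-yl phosphate | C=C(CCC1=C(C)CCCC1(C)C)OP(=O)(OCC)OCC
F5 | step 12 | 2-(but-3-yn-1-yl)-1,3,3-trimethylcyclohex-1-ene | C#CCCC1=C(C)CCCC1(C)C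
F6 | step 12 | dimethyl[(1E)-2-methyl-4-(2,6,6-trimethylcyclohex-1-en-1-yl)but-1-en-1-yl]alumane | C[Al](C)/C=C(\C)CCC1=C(C)CCCC1(C)C
F7 | step 12 | 2-[(3E)-4-iodo-3-methylbut-3-en-1-yl]-1,3,3-trimethylcyclohex-1-ene | I/C=C(\C)CCC1=C(C)CCCC1(C)C
F8 | step 12 | methyl (2S)-2-[(3S,6R)-6-methyl-6-[(3E)-4-methyl-6-(2,6,6-trimethylcyclohex-1-en-1-yl)hex-3-en-1-yn-1-yl]-1,2-dioxan-3-yl]propanoate | COC(=O)[C@@H](C)[C@@H]1CC[C@](C)(C#C/C=C(\C)CCC2=C(C)CCCC2(C)C)OO1
F9 | step 13 | methyl (2S)-2-[(3S,6R)-6-ethenyl-6-methyl-1,2-dioxan-3-yl]propanoate | COC(=O)[C@@H](C)[C@@H]1CC[C@](C)(C=C)OO1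
F10 | step 13 | methyl (2S)-2-[(3S,6S)-6-[2-(9-borabicyclo[3.3.1]nonan-9-yl)ethyl]-6-methyl-1,2-dioxan-3-yl]propanoate | COC(=O)[C@@H](C)[C@@H]1CC[C@](C)(CCB2C3CCCC2CCC3)OO1
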